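As the chemist at this flask, I turn the earlier runs into two times before integrating anything.

| flask | D | X | remark | time |
|---|---|---|---|---|
| ochre | 10 mM | 0.80 equiv | run made earlier |  |
| amber | 15 mM | 0.80 equiv | run made earlier |  |
| flask | 20 mM | 0.800 equiv |  | 8.0 min |

| run | time / min | D / % | J / % | G / % | Q / % |
|---|---|---|---|---|---|
| ochre | 0.667 | 82.2 | 5.3 | 0 | 11.3 |
| ochre | 1.50 | 65.8 | 10.0 | 0 | 24.8 |
| ochre | 3.00 | 47.8 | 12.9 | 0.8 | 38.1 |
| ochre | 5.00 | 36.5 | 16.5 | 1.2 | 44.9 |
| amber | 1.33 | 57.2 | 11.7 | 0.8 | 31.0 |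
| amber | 2.50 | 41.2 | 18.1 | 0 | 40.4 |
| amber | 4.00 | 30.0 | 19.4 | 0 | 48.2 |
| amber | 5.00 | 28.4 | 19.7 | 0 | 53.8 |

(readings scatter by 1 percentage point)

- where most of what was charged as D, at 8.0 min is found (Q / D / J / G)
- the largest share itself, whichever of these holds it, in percent of the D charged

- in percentages every species weighs as the D in it: one Q counts as two

The first time is the 8.0 min asked for. The second is τ, the time in which D halves, its second-order half-life, with the fraction of D left taken as one over one plus t/τ. The last readings give 2.87 min for ochre and 1.98 min for amber, and their products with the starting [D] stay close, 1.72 M·s and 1.78 M·s. So I scale by the charge at this fixed equivalence: the flask's half-time of D is 1.46 min.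

Then t/τ is 5.48, and D left is 15.5 %. At the last readings Q:J reads 2.72 in ochre and 2.73 in amber, pooled 2.73. Setting G aside, I reckon Q at 61.9 %, more than D or J.

The forecast says Q at 65 %: “Q holds the most”.

The flask gives Q at 59.6 %, with D at 14.3 % and J at 25.5 %.

    D + X → J (k = 0.210 M⁻¹ s⁻¹)
    D → G (k = 4.30 × 10⁻⁵ s⁻¹)
    2 D → Q (k = 0.220 M⁻¹ s⁻¹)
    X → Z (k = 0.00340 s⁻¹)

In this flask, the steps making Q and J did half of their turnover up to 8.0 min by 0.975 min and 1.02 min. In this flask X also went to Z, half of that turnover up to 8.0 min done by 2.05 min, and at 8.00 min X stood at 10.2 % of its charge. For the same flask read at 5.0 min, τ gives D 22.6 % and Q 56.6 %; computed, they are 20.6 % and 54.9 %.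

The data were computed for an exercise; noise was put on by code.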